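The cyclohexene (C1 methyl-bearing, C2, C3 benzofuranyl, C4 aroyl, C5 resorcinyl, C6; C7 the ketone carbon) is cut at C2–C3 and C4–C5. C3 is the β-carbon of a chalcone (C7–C4=C3), and C5, as an aryl ketone held cis to C2 by a (Z)-alkene C2=C1(Me)–C6, is an aldol acceptor for the C4 enolate. One rhodium-catalysed alkenylation–aldol step joins a benzofuranyl chalcone with a (Z)-alkenylboronate bearing that ketone, closes the ring and fixes C3. Dehydration, face-selective conjugate reduction, equilibration at C4 and MOM removal finish the synthesis.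

Key step: step 17

Remarks on the chemistry:
- The ring locants C1–C7 defined above are used in all names. The descriptors at C3 and C5 change in 28 and 29 only because the CIP ranking of the neighbours changes; the spatial arrangement does not.
- Assumption: (R)-BINAP is taken to deliver the alkenyl group to the enone face that gives 3R, by analogy with (E)-configured acyclic acceptors. The mirror-image ligand would be used if a model run showed the opposite sense.
- The boron group is installed while the ketone is still a dithiane, and the ketone is released last under buffered neutral conditions. The base-sensitive β,γ-unsaturated ketone therefore never meets palladium, alkoxide or phenoxide.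

Step 1
Reactants: 1 resorcinol
Product: 2 1,3-bis(methoxymethoxy)benzene
Conditions: MOMCl, NaH, DMF, 0 °C → rt
Reagents that add atoms: chloromethyl methyl ether, COCCl
Why: Williamson-type O-alkylation of both phenoxides with the reactive α-chloro ether should give the bis-acetal, which later directs both metalations.

Step 2
Reactants: 2 1,3-bis(methoxymethoxy)benzene
Product: 4 1,3-bis(methoxymethoxy)-2-(3-methylbut-2-en-1-yl)benzene, via 2,6-bis(methoxymethoxy)phenyllithium 3 (not isolated)
Conditions: n-BuLi, THF, 0 °C; then CuI (10 mol%), prenyl bromide, −40 °C → rt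
Reagents that add atoms: 1-bromo-3-methylbut-2-ene (prenyl bromide), CC(C)=CCBr
Why: Directed ortho-metalation occurs at the carbon flanked by both OMOM groups, and copper-catalysed SN2 allylation of the aryllithium keeps the prenyl unit linear.

Step 3
Reactants: 4 1,3-bis(methoxymethoxy)-2-(3-methylbut-2-en-1-yl)benzene
Product: 6 1-[2,4-bis(methoxymethoxy)-3-(3-methylbut-2-en-1-yl)phenyl]ethan-1-one, via 2,4-bis(methoxymethoxy)-3-prenylphenyllithium 5 (not isolated)
Conditions: n-BuLi, TMEDA, THF, −20 → 0 °C; then MeC(O)N(OMe)Me, −78 °C → rt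
Reagents that add atoms: N-methoxy-N-methylacetamide, CC(=O)N(C)OC
Why: A second directed ortho-metalation (the two remaining ortho positions are equivalent) is followed by acylation through the chelated tetrahedral adduct of the N-methoxy-N-methyl amide, which releases the methyl ketone only on work-up.

Step 4
Reactants: 7 3,5-dihydroxybenzaldehyde
Product: 8 3,5-bis(methoxymethoxy)benzaldehyde
Conditions: MOMCl, NaH, DMF, 0 °C → rt
Reagents that add atoms: chloromethyl methyl ether, COCCl
Why: O-alkylation of the two phenoxides gives base-stable acetals that survive every later basic and organometallic step.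

Step 5
Reactants: 8 3,5-bis(methoxymethoxy)benzaldehyde
Product: 9 1-ethynyl-3,5-bis(methoxymethoxy)benzene
Conditions: dimethyl (1-diazo-2-oxopropyl)phosphonate, K2CO3, MeOH, rt
Reagents that add atoms: dimethyl (1-diazo-2-oxopropyl)phosphonate, COP(=O)(OC)C(=[N+]=[N-])C(C)=O
Why: Seyferth–Gilbert homologation in the Ohira–Bestmann variant converts a non-enolisable aryl aldehyde into the terminal alkyne under mild carbonate conditions.

Step 6
Reactants: 10 2,4-dihydroxybenzaldehyde
Product: 11 2,4-dihydroxy-5-iodobenzaldehyde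
Conditions: ICl, AcOH, rt
Reagents that add atoms: iodine monochloride, ClI
Why: Electrophilic aromatic iodination should occur at C5 (ortho to the 4-OH, para to the 2-OH), the more accessible of the two doubly activated positions, since C3 is flanked by both hydroxyls.

Step 7
Reactants: 11 2,4-dihydroxy-5-iodobenzaldehyde; 9 1-ethynyl-3,5-bis(methoxymethoxy)benzene
Product: 13 2-[3,5-bis(methoxymethoxy)phenyl]-6-hydroxy-1-benzofuran-5-carbaldehyde, via 5-arylethynyl-2,4-dihydroxybenzaldehyde 12 (not isolated)
Conditions: PdCl2(PPh3)2 (3 mol%), CuI (5 mol%), Et3N, DMF, rt → 70 °C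
Reagents that add atoms: none
Why: Sonogashira coupling is followed by 5-endo-dig heteroannulation of the ortho-alkynylphenol; only the 4-OH is ortho to the alkyne, so the aldehyde ends at C5 and the chelated hydroxyl at C6 of the benzofuran.

Step 8
Reactants: 13 2-[3,5-bis(methoxymethoxy)phenyl]-6-hydroxy-1-benzofuran-5-carbaldehyde
Product: 14 2-[3,5-bis(methoxymethoxy)phenyl]-6-(methoxymethoxy)-1-benzofuran-5-carbaldehyde
Conditions: MOMCl, NaH, DMF, 0 °C → rt
Reagents that add atoms: chloromethyl methyl ether, COCCl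
Why: O-alkylation of the salicylaldehyde-type phenoxide removes the last free phenol, which would otherwise deactivate the aldehyde in the condensation and protonate the rhodium enolate later.

Step 9
Reactants: 6 1-[2,4-bis(methoxymethoxy)-3-(3-methylbut-2-en-1-yl)phenyl]ethan-1-one; 14 2-[3,5-bis(methoxymethoxy)phenyl]-6-(methoxymethoxy)-1-benzofuran-5-carbaldehyde
Product: 15 (2E)-1-[2,4-bis(methoxymethoxy)-3-(3-methylbut-2-en-1-yl)phenyl]-3-{2-[3,5-bis(methoxymethoxy)phenyl]-6-(methoxymethoxy)-1-benzofuran-5-yl}prop-2-en-1-one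
Conditions: KOH, EtOH/THF, rt
Reagents that add atoms: none
Why: Claisen–Schmidt condensation of a methyl ketone with a non-enolisable aldehyde, with E1cB loss of water, should give the (E)-enone under thermodynamic control.

Step 10
Reactants: 16 propargyl alcohol
Product: 18 (2Z)-3-iodo-2-methylprop-2-en-1-ol, via (Z)-alkenylmagnesium alkoxide 17 (not isolated)
Conditions: MeMgBr (2.2 equiv), CuI (10 mol%), Et2O/THF, −10 °C → rt; then I2, −78 → 0 °C
Reagents that add atoms: methylmagnesium bromide, C[Mg]Br; iodine, II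
Why: Alkoxide-directed, copper-catalysed anti-carbomagnesiation places magnesium on the terminal carbon cis to the CH2O group, and iodinolysis with retention fixes the (Z)-iodoalkene.

Step 11
Reactants: 18 (2Z)-3-iodo-2-methylprop-2-en-1-ol
Product: 19 (1Z)-3-bromo-1-iodo-2-methylprop-1-ene
Conditions: CBr4, PPh3, CH2Cl2, 0 °C
Reagents that add atoms: tetrabromomethane, BrC(Br)(Br)Br
Why: The Appel reaction replaces the primary allylic hydroxyl by SN2 displacement of the alkoxyphosphonium ion without touching the alkene geometry.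

Step 12
Reactants: 10 2,4-dihydroxybenzaldehyde
Product: 20 4-(1,3-dithian-2-yl)benzene-1,3-diol
Conditions: HS(CH2)3SH, BF3·OEt2 (cat.), CH2Cl2/THF, 0 °C → rt
Reagents that add atoms: propane-1,3-dithiol, SCCCS
Why: Lewis-acid-catalysed dithioacetalisation is run on the free phenol because the thiol/BF3 combination would cleave MOM ethers.

Step 13
Reactants: 20 4-(1,3-dithian-2-yl)benzene-1,3-diol
Product: 21 2-[2,4-bis(methoxymethoxy)phenyl]-1,3-dithiane
Conditions: MOMCl, NaH, DMF, 0 °C → rt
Reagents that add atoms: chloromethyl methyl ether, COCCl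
Why: NaH deprotonates only the phenols (the dithiane C–H is far less acidic), so O-alkylation gives the bis-MOM ether cleanly.

Step 14
Reactants: 21 2-[2,4-bis(methoxymethoxy)phenyl]-1,3-dithiane; 19 (1Z)-3-bromo-1-iodo-2-methylprop-1-ene
Product: 23 2-[2,4-bis(methoxymethoxy)phenyl]-2-[(2Z)-3-iodo-2-methylprop-2-en-1-yl]-1,3-dithiane, via 2-aryl-2-lithio-1,3-dithiane 22 (not isolated)
Conditions: n-BuLi, THF, −78 → −40 °C; then 19, −78 °C → rt
Reagents that add atoms: none
Why: Corey–Seebach alkylation: the benzylic dithiane C–H is removed at low temperature in preference to ring metalation, and the stabilised anion displaces the allylic bromide by SN2 while the alkenyl iodide stays inert.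

Step 15
Reactants: 23 2-[2,4-bis(methoxymethoxy)phenyl]-2-[(2Z)-3-iodo-2-methylprop-2-en-1-yl]-1,3-dithiane
Product: 25 2-[(1Z)-3-{2-[2,4-bis(methoxymethoxy)phenyl]-1,3-dithian-2-yl}-2-methylprop-1-en-1-yl]-4,4,5,5-tetramethyl-1,3,2-dioxaborolane, via (Z)-alkenyllithium 24 (not isolated)
Conditions: t-BuLi (2.1 equiv), Et2O, −78 °C; then i-PrOBpin, −78 °C → rt
Reagents that add atoms: 2-isopropoxy-4,4,5,5-tetramethyl-1,3,2-dioxaborolane, CC(C)OB1OC(C)(C)C(C)(C)O1
Why: Lithium–iodine exchange at −78 °C is faster than any ring metalation and proceeds with retention, and trapping of the configurationally stable alkenyllithium with the borate ester gives the (Z)-alkenyl pinacol boronate without palladium or base.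

Step 16
Reactants: 25 2-[(1Z)-3-{2-[2,4-bis(methoxymethoxy)phenyl]-1,3-dithian-2-yl}-2-methylprop-1-en-1-yl]-4,4,5,5-tetramethyl-1,3,2-dioxaborolane
Product: 26 (3Z)-1-[2,4-bis(methoxymethoxy)phenyl]-3-methyl-4-(4,4,5,5-tetramethyl-1,3,2-dioxaborolan-2-yl)but-3-en-1-one
Conditions: MeI, CaCO3, MeCN/H2O (9:1), 40 °C
Reagents that add atoms: water, O
Why: Alkylative dithiane hydrolysis (S-methylation, then attack of water) releases the aryl ketone at buffered neutral pH, so the β,γ-alkene should not move into conjugation and the C–B bond and MOM ethers stay intact.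

Step 17
Reactants: 15 (2E)-benzofuranyl chalcone; 26 (3Z)-keto alkenylboronate
Product: 27 (3R,4S,5R)-aldol: [2,4-bis(methoxymethoxy)-3-(3-methylbut-2-en-1-yl)phenyl] ketone at C4 of a 1-methylcyclohex-1-ene carrying the 2-[3,5-bis(methoxymethoxy)phenyl]-6-(methoxymethoxy)-1-benzofuran-5-yl group at C3 and both hydroxyl and 2,4-bis(methoxymethoxy)phenyl at C5 (aroyl trans to benzofuranyl, hydroxyl cis to aroyl)
Conditions: [Rh(OH)(cod)]2 (3 mol%), (R)-BINAP (7 mol%), 26 (1.5 equiv), 1,4-dioxane/H2O (20:1), 50 °C, argon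
Reagents that add atoms: none
Why: Proposed new method: transmetalation of 26 to the hydroxorhodium–(R)-BINAP complex gives a (Z)-alkenyl complex of monovalent rhodium, which inserts the chalcone alkene (C2–C3 bond) to form an oxa-π-allyl rhodium enolate at C4–C7; this enolate adds to the tethered C5 ketone before water can protonate it, and hydrolysis of the rhodium alkoxide returns the hydroxo catalyst. The closest known reactions are the rhodium/BINAP-catalysed conjugate addition of alkenylboron reagents to enones (Hayashi–Miyaura reaction) and the rhodium-catalysed conjugate addition–aldol cyclisation in which the ketone is carried by the enone, so the only new element is that the ketone sits on the boron partner. The cyclohexene closes by 6-exo-trig (enolexo) aldol addition of C4 to C5 through a chelated chair-like transition state, made possible by the (Z)-alkene that holds C2 and C6 cis. C3 is set by the ligand, which is expected to direct the alkenyl group to the enone face that gives 3R, while C4 (aroyl trans to benzofuranyl) and C5 (hydroxyl cis to aroyl) follow from the (Z)-enolate and the closed transition state and are both reset later. The step needs 1,4- before 1,2-addition and ring closure before enolate protonation: the ortho-alkoxy aryl ketones are hindered toward direct addition, the amount of water is kept small, and base is left out so that the β,γ-unsaturated ketone of 26 does not isomerise.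

Step 18
Reactants: 27 (3R,4S,5R)-aldol
Product: 28 (3S)-cyclohexa-1,4-dienyl aryl ketone (C4=C5 enone; C3 spatially unchanged)
Conditions: Ph2S[OC(CF3)2Ph]2 (Martin sulfurane), CH2Cl2, 0 °C → rt, argon; used at once
Reagents that add atoms: none
Why: Sulfurane dehydration via the alkoxysulfonium ion should remove the C4–H, which is acidified by the ketone and anti-periplanar to the axial C5–O bond, giving the conjugated C4=C5 enone under neutral conditions that spare the MOM ethers, the prenyl group and C3.

Step 19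
Reactants: 28 (3S)-cyclohexa-1,4-dienyl aryl ketone
Product: 30 (3R,4R,5S)-hepta-MOM all-trans ketone, via silyl enol ether 29 (not isolated)
Conditions: Cu(OAc)2·H2O (5 mol%), 1,2-(Ph2P)2C6H4 (5 mol%), (EtO)2MeSiH, toluene, rt, argon; then NaOMe, MeOH/THF, rt
Reagents that add atoms: none
Why: Copper hydride conjugate reduction (1,4-hydrosilylation) delivers hydride to C5 on the ring face opposite the C3 benzofuranyl group, which allylic strain with the C4 aroyl group holds pseudoaxial, so C5–aryl ends cis to C3–benzofuranyl; methoxide then cleaves the silyl enol ether and equilibrates C4 to the all-equatorial trans,trans ketone.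

Step 20
Reactants: 30 (3R,4R,5S)-hepta-MOM all-trans ketone
Product: 31 target, [2,4-dihydroxy-3-(3-methylbut-2-en-1-yl)phenyl] (3R,4R,5S)-3-[2-(3,5-dihydroxyphenyl)-6-hydroxy-1-benzofuran-5-yl]-5-(2,4-dihydroxyphenyl)-1-methylcyclohex-1-en-4-yl ketone
Conditions: aq. HCl (2 M)/MeOH/THF, 35 °C, argon
Reagents that add atoms: none
Why: Acid-catalysed acetal exchange with methanol removes all seven MOM ethers under mild conditions of the kind used for ortho-prenylated polyphenols, and the all-trans arrangement is the thermodynamic one, so enolisation at C4 cannot erode it.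

Compound list
1 | resorcinol | Oc1cccc(O)c1 | starting material
2 | 1,3-bis(methoxymethoxy)benzene | COCOc1cccc(OCOC)c1 | intermediate
3 | 2,6-bis(methoxymethoxy)phenyllithium | [Li]c1c(OCOC)cccc1OCOC | intermediate
4 | 1,3-bis(methoxymethoxy)-2-(3-methylbut-2-en-1-yl)benzene | CC(C)=CCc1c(OCOC)cccc1OCOC | intermediate
5 | [2,4-bis(methoxymethoxy)-3-(3-methylbut-2-en-1-yl)phenyl]lithium | [Li]c1ccc(OCOC)c(CC=C(C)C)c1OCOC | intermediate
6 | 1-[2,4-bis(methoxymethoxy)-3-(3-methylbut-2-en-1-yl)phenyl]ethan-1-one | CC(=O)c1ccc(OCOC)c(CC=C(C)C)c1OCOC | intermediate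
7 | 3,5-dihydroxybenzaldehyde | O=Cc1cc(O)cc(O)c1 | starting material
8 | 3,5-bis(methoxymethoxy)benzaldehyde | COCOc1cc(C=O)cc(OCOC)c1 | intermediate
9 | 1-ethynyl-3,5-bis(methoxymethoxy)benzene | C#Cc1cc(OCOC)cc(OCOC)c1 | intermediate
10 | 2,4-dihydroxybenzaldehyde | O=Cc1ccc(O)cc1O | starting material
11 | 2,4-dihydroxy-5-iodobenzaldehyde | O=Cc1cc(I)c(O)cc1O | intermediate
12 | 5-{[3,5-bis(methoxymethoxy)phenyl]ethynyl}-2,4-dihydroxybenzaldehyde | O=Cc1cc(C#Cc2cc(OCOC)cc(OCOC)c2)c(O)cc1O | intermediate
13 | 2-[3,5-bis(methoxymethoxy)phenyl]-6-hydroxy-1-benzofuran-5-carbaldehyde | O=Cc1cc2cc(-c3cc(OCOC)cc(OCOC)c3)oc2cc1O | intermediate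
14 | 2-[3,5-bis(methoxymethoxy)phenyl]-6-(methoxymethoxy)-1-benzofuran-5-carbaldehyde | COCOc1cc2oc(-c3cc(OCOC)cc(OCOC)c3)cc2cc1C=O | intermediate
15 | (2E)-1-[2,4-bis(methoxymethoxy)-3-(3-methylbut-2-en-1-yl)phenyl]-3-{2-[3,5-bis(methoxymethoxy)phenyl]-6-(methoxymethoxy)-1-benzofuran-5-yl}prop-2-en-1-one | CC(C)=CCc1c(OCOC)ccc(C(=O)/C=C/c2cc3cc(-c4cc(OCOC)cc(OCOC)c4)oc3cc2OCOC)c1OCOC | intermediate
16 | propargyl alcohol (prop-2-yn-1-ol) | OCC#C | starting material
17 | bromomagnesium (2Z)-3-(bromomagnesio)-2-methylprop-2-en-1-olate | C/C(CO[Mg]Br)=C/[Mg]Br | intermediate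
18 | (2Z)-3-iodo-2-methylprop-2-en-1-ol | C/C(CO)=C/I | intermediate
19 | (1Z)-3-bromo-1-iodo-2-methylprop-1-ene | C/C(CBr)=C/I | intermediate
20 | 4-(1,3-dithian-2-yl)benzene-1,3-diol | Oc1ccc(C2SCCCS2)c(O)c1 | intermediate
21 | 2-[2,4-bis(methoxymethoxy)phenyl]-1,3-dithiane | COCOc1ccc(C2SCCCS2)c(OCOC)c1 | intermediate
22 | 2-[2,4-bis(methoxymethoxy)phenyl]-2-lithio-1,3-dithiane | [Li]C1(c2ccc(OCOC)cc2OCOC)SCCCS1 | intermediate
23 | 2-[2,4-bis(methoxymethoxy)phenyl]-2-[(2Z)-3-iodo-2-methylprop-2-en-1-yl]-1,3-dithiane | C/C(CC1(c2ccc(OCOC)cc2OCOC)SCCCS1)=C/I | intermediate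
24 | (1Z)-3-{2-[2,4-bis(methoxymethoxy)phenyl]-1,3-dithian-2-yl}-2-methylprop-1-en-1-yllithium | C/C(CC1(c2ccc(OCOC)cc2OCOC)SCCCS1)=C/[Li] | intermediate
25 | 2-[(1Z)-3-{2-[2,4-bis(methoxymethoxy)phenyl]-1,3-dithian-2-yl}-2-methylprop-1-en-1-yl]-4,4,5,5-tetramethyl-1,3,2-dioxaborolane | C/C(CC1(c2ccc(OCOC)cc2OCOC)SCCCS1)=C/B1OC(C)(C)C(C)(C)O1 | intermediate
26 | (3Z)-1-[2,4-bis(methoxymethoxy)phenyl]-3-methyl-4-(4,4,5,5-tetramethyl-1,3,2-dioxaborolan-2-yl)but-3-en-1-one | CC1(C)OB(/C=C(/C)CC(=O)c2ccc(OCOC)cc2OCOC)OC1(C)C | intermediate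
27 | (3R,4S,5R)-aldol: hepta-MOM aryl ketone at C4 of 1-methylcyclohex-1-ene with benzofuranyl at C3 and hydroxyl plus 2,4-bis(methoxymethoxy)phenyl at C5; aroyl trans to benzofuranyl, hydroxyl cis to aroyl | CC(C)=CCc1c(OCOC)ccc(C(=O)[C@@H]2[C@@](O)(c3ccc(OCOC)cc3OCOC)CC(C)=C[C@H]2c2cc3cc(-c4cc(OCOC)cc(OCOC)c4)oc3cc2OCOC)c1OCOC | intermediate
28 | (3S)-hepta-MOM 1-methylcyclohexa-1,4-dien-4-yl aryl ketone with benzofuranyl at C3 and 2,4-bis(methoxymethoxy)phenyl at C5 | CC(C)=CCc1c(OCOC)ccc(C(=O)C2=C(c3ccc(OCOC)cc3OCOC)CC(C)=C[C@H]2c2cc3cc(-c4cc(OCOC)cc(OCOC)c4)oc3cc2OCOC)c1OCOC | intermediate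
29 | (3S,5R)-diethoxy(methyl)silyl enol ether of 30 (exocyclic C4=C7, enol ether geometry not defined; C3–H and C5–H on the same face) | CC(C)=CCc1c(OCOC)ccc(C(O[Si](C)(OCC)OCC)=C2[C@@H](c3ccc(OCOC)cc3OCOC)CC(C)=C[C@H]2c2cc3cc(-c4cc(OCOC)cc(OCOC)c4)oc3cc2OCOC)c1OCOC | intermediate
30 | (3R,4R,5S)-hepta-MOM all-trans ketone: benzofuranyl at C3 and aryl at C5 cis to each other, both trans to the aroyl group at C4 | CC(C)=CCc1c(OCOC)ccc(C(=O)[C@@H]2[C@@H](c3ccc(OCOC)cc3OCOC)CC(C)=C[C@H]2c2cc3cc(-c4cc(OCOC)cc(OCOC)c4)oc3cc2OCOC)c1OCOC | intermediate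
31 | CNP0150120.1: [2,4-dihydroxy-3-(3-methylbut-2-en-1-yl)phenyl] (3R,4R,5S)-3-[2-(3,5-dihydroxyphenyl)-6-hydroxy-1-benzofuran-5-yl]-5-(2,4-dihydroxyphenyl)-1-methylcyclohex-1-en-4-yl ketone | CC(C)=CCc1c(O)ccc(C(=O)[C@@H]2[C@@H](c3ccc(O)cc3O)CC(C)=C[C@H]2c2cc3cc(-c4cc(O)cc(O)c4)oc3cc2O)c1O | target

Total step count: 20.
Longest linear sequence: 9 steps (steps 10, 11, 14, 15, 16, 17, 18, 19, 20; the aldehyde branch through steps 4, 5, 7, 8, 9 is equally long).

Steps most likely to fail

1. Step 17 (proposed new method). The rhodium enolate may be protonated by water before it closes the ring, the pinacol ester may transmetalate slowly without base, the β,γ-unsaturated ketone may isomerise, or face selection at C3 may be poor. The fallback replaces the annulation by the known Diels–Alder reaction of a 2'-hydroxychalcone with a dehydroprenyl arene, promoted by a chiral boron complex. It sets out from 6, 10 and 14.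
   - Compound 10 is MOM-protected (MOMCl, NaH) to 2,4-bis(methoxymethoxy)benzaldehyde F1.
   - Claisen–Schmidt condensation of 6 with F1 (KOH, EtOH) should give the tetra-MOM chalcone F2.
   - Brief treatment with dilute HCl in MeOH at 0 °C should remove the carbonyl-chelated ortho MOM group first, giving the 2'-hydroxychalcone F3.
   - Wittig olefination of 14 with the ylide from (2-methylprop-2-en-1-yl)triphenylphosphonium chloride and n-BuLi, then iodine-catalysed isomerisation, should give the (E)-diene F4.
   - Cycloaddition of F3 with F4, mediated by a boron complex made from BH3·THF, AcOH and the appropriate enantiomer of an axially chiral biaryl diol, is expected to give endo and exo adducts. The exo (all-trans) adduct F5 is separated and deprotected under the conditions of step 20, coming back to the route at 31.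

2. Step 19. Hydrocupration of the tetrasubstituted, α-substituted enone may be slow, 1,2-reduction may compete, hydride may reach C5 from the wrong face, or the cyclohexadiene may aromatise in air. The fallback sets out from 28 and changes hydride insertion to electron transfer. SmI2 in THF/MeOH at −78 °C should reduce the aroyl-styrene chromophore stepwise, with C5 set by protonation of the benzylic organosamarium on the face away from the pseudoaxial C3 group. The saturated ketone is expected as a mixture at C4, namely 30 and its C4 epimer, the all-cis hepta-MOM ketone F6. NaOMe in MeOH converges the mixture on 30, where the route is rejoined.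

3. Step 20. Under protic acid the prenyl group may cyclise onto the neighbouring phenol, the ring alkene may be attacked by an ortho hydroxyl, or some of the seven acetals may resist cleavage. The fallback sets out from 30 and avoids protic acid by a two-stage silyl transfer. TESOTf with 2,2'-bipyridyl in CH2Cl2 at 0 °C should exchange each aryl MOM ether for a silyl ether, giving the heptakis(triethylsilyl) ether F7. TBAF buffered with AcOH in THF at 0 °C then frees the phenols and returns to the route at 31.

Further compounds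
F1 | step 17 | 2,4-bis(methoxymethoxy)benzaldehyde | COCOc1ccc(C=O)c(OCOC)c1
F2 | step 17 | (2E)-1-[2,4-bis(methoxymethoxy)-3-(3-methylbut-2-en-1-yl)phenyl]-3-[2,4-bis(methoxymethoxy)phenyl]prop-2-en-1-one | CC(C)=CCc1c(OCOC)ccc(C(=O)/C=C/c2ccc(OCOC)cc2OCOC)c1OCOC
F3 | step 17 | (2E)-3-[2,4-bis(methoxymethoxy)phenyl]-1-[2-hydroxy-4-(methoxymethoxy)-3-(3-methylbut-2-en-1-yl)phenyl]prop-2-en-1-one | CC(C)=CCc1c(OCOC)ccc(C(=O)/C=C/c2ccc(OCOC)cc2OCOC)c1O
F4 | step 17 | 2-[3,5-bis(methoxymethoxy)phenyl]-6-(methoxymethoxy)-5-[(1E)-3-methylbuta-1,3-dien-1-yl]-1-benzofuran | CC(=C)/C=C/c1cc2cc(-c3cc(OCOC)cc(OCOC)c3)oc2cc1OCOC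
F5 | step 17 | (3R,4R,5S)-hexa-MOM all-trans adduct with free 2-hydroxyl on the aroyl ring | CC(C)=CCc1c(OCOC)ccc(C(=O)[C@@H]2[C@@H](c3ccc(OCOC)cc3OCOC)CC(C)=C[C@H]2c2cc3cc(-c4cc(OCOC)cc(OCOC)c4)oc3cc2OCOC)c1O
F6 | step 19 | (3R,4S,5S)-hepta-MOM all-cis ketone (C4 epimer of 30) | CC(C)=CCc1c(OCOC)ccc(C(=O)[C@H]2[C@@H](c3ccc(OCOC)cc3OCOC)CC(C)=C[C@H]2c2cc3cc(-c4cc(OCOC)cc(OCOC)c4)oc3cc2OCOC)c1OCOC
F7 | step 20 | (3R,4R,5S)-heptakis(triethylsilyl) ether of 31 | CC(C)=CCc1c(O[Si](CC)(CC)CC)ccc(C(=O)[C@@H]2[C@@H](c3ccc(O[Si](CC)(CC)CC)cc3O[Si](CC)(CC)CC)CC(C)=C[C@H]2c2cc3cc(-c4cc(O[Si](CC)(CC)CC)cc(O[Si](CC)(CC)CC)c4)oc3cc2O[Si](CC)(CC)CC)c1O[Si](CC)(CC)CC
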